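**Plan**
Cuts, in retrosynthetic order: C8–CMe2 of the 1,1-dimethylallyl group (back to an O7 prenyl ether); O1–C2 and the C3–O bond (ring C, back to a 2'-hydroxychalcone); C4a–C5 (ring A, back to an open chain); C4–C4a; C2–C3 (the chalcone alkene); C5'–CH2 (ring B prenyl).
Enabling feature: ring A carries oxygen on C5, C7 and C8a in a 1,3,5 array and the acyl carbon C4 on C4a. It is therefore an acylphloroglucinol, the Claisen-folded form of a cinnamoyl-started 3,5,7-trioxo acid. A 6-(acylmethyl)-4-hydroxy-2-pyrone is the same nine-carbon chain with its carboxyl carbon stored as a lactone.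
Forward order: ring B is bought and prenylated. The chain grows by two carbons (olefination) and then by six (pyrone dianion). Ring A closes by refolding the pyrone, ring C closes oxidatively, and the last C–C bond comes from a [3,3] shift from O7 to C8.
Stereochemistry: the target has no stereocentre. Only the E alkene of the cinnamoyl unit needs control (olefination), and the two transient centres of the dihydroflavonol are erased on oxidation.

Key step: step 5

Remark: chromenones carry flavonoid numbering (ring B primed). In chalcones the ketone-bearing ring A is primed and Cα/Cβ are the alkene carbons. C1–C9 number the trioxo ester chain from the ester carbon. Ar = 3,4-bis(methoxymethoxy)-5-(3-methylbut-2-enyl)phenyl. All starting materials are assumed to be catalogue compounds.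

Step 1
Reactants: 1 3-bromo-4,5-dihydroxybenzaldehyde
Product: 2 3-bromo-4,5-bis(methoxymethoxy)benzaldehyde
Conditions: MOMCl (2.6 equiv), iPr2NEt (3 equiv), CH2Cl2, 0 °C → rt
Reagents that add atoms: chloromethyl methyl ether (MOMCl), COCCl
Why: Double O-alkylation of the catechol with MOMCl and an amine base (Williamson-type acetal ether formation) is routine, and MOM is chosen because it withstands palladium catalysis, lithium amide, methoxide, alkaline peroxide and heat yet leaves under acid mild enough for the two C5 alkenyl groups.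

Step 2
Reactants: 2 3-bromo-4,5-bis(methoxymethoxy)benzaldehyde; 3 tributyl(3-methylbut-2-enyl)stannane
Product: 4 3,4-bis(methoxymethoxy)-5-(3-methylbut-2-enyl)benzaldehyde
Conditions: Pd(PPh3)4 (5 mol %), DMF, 100 °C, Ar
Reagents that add atoms: none
Why: In this Stille cross-coupling zerovalent palladium inserts into the aryl C–Br bond, tin hands over the allylic group and reductive elimination at the unsubstituted allyl terminus gives the linear prenyl arene, with the formyl group tolerated as in the routine Stille allylation of bromobenzaldehydes.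

Step 3
Reactants: 4 3,4-bis(methoxymethoxy)-5-(3-methylbut-2-enyl)benzaldehyde; 5 diethyl [2-(methoxy(methyl)amino)-2-oxoethyl]phosphonate
Product: 6 (E)-3-Ar-N-methoxy-N-methylprop-2-enamide
Conditions: NaH (1.2 equiv), THF, 0 °C → rt
Reagents that add atoms: none
Why: Horner–Wadsworth–Emmons olefination of an aromatic aldehyde with an amide-stabilised phosphonate anion should give the E alkene and adds the carbons that become C3 and C4 already at the acyl-donor oxidation level.

Step 4
Reactants: 7 4-hydroxy-6-methylpyran-2-one; 6 (E)-3-Ar-N-methoxy-N-methylprop-2-enamide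
Product: 9 4-hydroxy-6-[(E)-4-Ar-2-oxobut-3-enyl]pyran-2-one, via dilithiated pyrone 8 (not isolated)
Conditions: 7 (1.5 equiv), LiN(iPr)2 (3.1 equiv), THF–DMPU, −78 → −30 °C; then 6 (1 equiv), −78 → −20 °C; cold 1 M HCl to pH 4
Reagents that add atoms: none
Why: C-acylation of the 6-methyl carbanion of the dilithiated pyrone by a carboxylic acid derivative is a known reaction of this dianion, the hard terminal carbanion should attack the amide carbonyl in 1,2 fashion, and the lithium-chelated tetrahedral adduct of the N-methoxy-N-methylamide lasts until the quench, so that neither double addition nor proton transfer from the acidic product consumes the nucleophile.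

Step 5
Reactants: 9 4-hydroxy-6-[(E)-4-Ar-2-oxobut-3-enyl]pyran-2-one
Product: 11 (E)-3-Ar-1-(2,4,6-trihydroxyphenyl)prop-2-en-1-one, via methyl triketo ester 10 (not isolated)
Conditions: Mg(OMe)2 (5 equiv), MeOH, reflux, Ar; cold 1 M HCl to pH 4
Reagents that add atoms: none
Why: Methoxide, helped by divalent magnesium bound to the pyrone oxygens, adds to the lactone carbonyl of 9 and opens the ring to the chelated methyl 3,5,7-trioxo ester 10, whose C6 methylene (between the C5 and C7 ketones) acylates itself at the ester carbon C1, after which loss of methoxide and threefold enolisation give aromatic ring A of 11, an isomer of 9. The closest known reaction type is the base-induced opening of 6-(acylmethyl)-4-hydroxy-2-pyrones followed by Claisen (Dieckmann-type) cyclisation of the 3,5,7-triketo esters to acylphloroglucinols. The single ring closed is carbocyclic ring A, by a 6-(enolexo)-exo-trig attack that forms C1'–C2' of the chalcone, which is C4a–C5 of the flavonol (equivalently C4a–C8a, since the two ortho carbons stay equivalent until step 7). No stereocentre is created and the E alkene is a spectator. Only two carbocyclic six-ring closures are geometrically open, C6 onto C1 (Claisen) and C2 onto C7 (aldol), because the other doubly activated methylene C4 could only form a four-membered ring; the Claisen mode should win since magnesium chelation of the 5,7-dicarbonyl unit places the nucleophilic site at C6, the C7 carbonyl is a donor-aryl-conjugated cinnamoyl ketone and a poor aldol acceptor, and aromatisation makes the closure irreversible, whereas relactonisation is reversible under methoxide. The magnesium phenoxide–carbonyl chelate of 11 should also hold back oxa-Michael closure of the product until the cold acidic quench.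

Step 6
Reactants: 11 (E)-3-Ar-1-(2,4,6-trihydroxyphenyl)prop-2-en-1-one; 12 3-methylbut-2-en-1-ol
Product: 13 (E)-3-Ar-1-[2,6-dihydroxy-4-(3-methylbut-2-enyloxy)phenyl]prop-2-en-1-one
Conditions: 12 (1.05 equiv), PPh3 (1.05 equiv), DIAD (1.05 equiv, added last), THF, 0 °C
Reagents that add atoms: none
Why: Mitsunobu etherification alkylates on oxygen only and so sidesteps the C-prenylation that acylphloroglucinol anions suffer with prenyl halides, it should pick the 4'-OH because this is the most acidic (para to the carbonyl) and least hindered hydroxyl while the 2'- and 6'-OH share the carbonyl hydrogen bond, and it needs no base that would drive oxa-Michael closure.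

Step 7
Reactants: 13 (E)-3-Ar-1-[2,6-dihydroxy-4-(3-methylbut-2-enyloxy)phenyl]prop-2-en-1-one
Product: 14 (E)-3-Ar-1-[2-hydroxy-6-(methoxymethoxy)-4-(3-methylbut-2-enyloxy)phenyl]prop-2-en-1-one
Conditions: MOMCl (1.2 equiv), K2CO3 (2.5 equiv), acetone, 0 °C → reflux
Reagents that add atoms: chloromethyl methyl ether (MOMCl), COCCl
Why: One of the two equivalent ortho hydroxyls is alkylated and the other then stays locked in the hydrogen bond to the carbonyl, the self-limiting selectivity known from the preparation of 2-hydroxy-4,6-bis(methoxymethoxy)acetophenone, and carbonate in hot acetone reopens by E1cB any material that had closed by oxa-Michael addition, so that all of it should drain to the open-chain ether.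

Step 8
Reactants: 14 (E)-3-Ar-1-[2-hydroxy-6-(methoxymethoxy)-4-(3-methylbut-2-enyloxy)phenyl]prop-2-en-1-one
Product: 16 2-Ar-3-hydroxy-5-(methoxymethoxy)-7-(3-methylbut-2-enyloxy)chromen-4-one, via trans-dihydroflavonol 15 (not isolated)
Conditions: 30 % aq. H2O2 (excess), 3 M aq. NaOH, MeOH, 0 °C → rt; dilute HCl to pH 5
Reagents that add atoms: hydrogen peroxide, OO
Why: In the Algar–Flynn–Oyamada reaction hydroperoxide delivers oxygen to Cα of the enone, the 2'-phenoxide bonds to Cβ to close ring C as the trans-dihydroflavonol 15 and excess alkaline peroxide dehydrogenates it, the nucleophilic oxidant ignores the two electron-rich trisubstituted alkenes, and the para oxygen donor of ring B together with the low temperature should favour attack at Cβ over the five-ring (aurone) pathway, as known for 2'-hydroxy-4',6'-bis(methoxymethoxy)chalcones.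

Step 9
Reactants: 16 2-Ar-3-hydroxy-5-(methoxymethoxy)-7-(3-methylbut-2-enyloxy)chromen-4-one
Product: 17 2-Ar-3,7-dihydroxy-5-(methoxymethoxy)-8-(2-methylbut-3-en-2-yl)chromen-4-one
Conditions: Eu(fod)3 (10 mol %), NaHCO3 (1 equiv), PhCl, 90 °C, Ar
Reagents that add atoms: none
Why: In this Lewis-acid-catalysed aromatic Claisen rearrangement the [3,3] shift inverts the prenyl unit to the 1,1-dimethylallyl group and rearomatising enolisation frees the 7-OH, C8 should be preferred because the C7–C8 bond of the benzopyranone has the higher double-bond character (7-allyloxychromones and 7-allyloxyflavones migrate to C8) and C6 is buttressed by the 5-OMOM group, and trivalent europium bound at the C4 carbonyl, which is conjugated with O7 through C4a, polarises the O7–CH2 bond enough for a temperature at which the abnormal Claisen pathway stays silent.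

Step 10
Reactants: 17 2-Ar-3,7-dihydroxy-5-(methoxymethoxy)-8-(2-methylbut-3-en-2-yl)chromen-4-one
Product: 18 2-[3,4-dihydroxy-5-(3-methylbut-2-enyl)phenyl]-3,5,7-trihydroxy-8-(2-methylbut-3-en-2-yl)chromen-4-one (target)
Conditions: conc. HCl (cat.), MeOH, rt → 40 °C, Ar
Reagents that add atoms: none
Why: Acid-catalysed transacetalisation of the three aryl MOM ethers to dimethoxymethane is faster than protonation of the prenyl or vinyl double bonds, as in the customary last-step unmasking of ortho-prenylated polyphenols, so low acid strength and temperature should avoid ring closure of a phenol onto a side chain.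

**Compound list**
1 | 3-bromo-4,5-dihydroxybenzaldehyde | O=Cc1cc(O)c(O)c(Br)c1 | starting material
2 | 3-bromo-4,5-bis(methoxymethoxy)benzaldehyde | O=Cc1cc(OCOC)c(OCOC)c(Br)c1 | intermediate
3 | tributyl(3-methylbut-2-enyl)stannane | CCCC[Sn](CCCC)(CCCC)CC=C(C)C | starting material
4 | 3,4-bis(methoxymethoxy)-5-(3-methylbut-2-enyl)benzaldehyde | O=Cc1cc(OCOC)c(OCOC)c(CC=C(C)C)c1 | intermediate
5 | diethyl [2-(methoxy(methyl)amino)-2-oxoethyl]phosphonate | CCOP(=O)(CC(=O)N(C)OC)OCC | starting material
6 | (E)-3-[3,4-bis(methoxymethoxy)-5-(3-methylbut-2-enyl)phenyl]-N-methoxy-N-methylprop-2-enamide | CON(C)C(=O)/C=C/c1cc(OCOC)c(OCOC)c(CC=C(C)C)c1 | intermediate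
7 | 4-hydroxy-6-methylpyran-2-one | Cc1cc(O)cc(=O)o1 | starting material
8 | dilithium salt of 4-oxido-6-methylidepyran-2-one (O4,CH2 dianion of 7) | [Li+].[Li+].[CH2-]c1cc([O-])cc(=O)o1 | intermediate
9 | 4-hydroxy-6-{(E)-4-[3,4-bis(methoxymethoxy)-5-(3-methylbut-2-enyl)phenyl]-2-oxobut-3-enyl}pyran-2-one | O=c1cc(O)cc(CC(=O)/C=C/c2cc(OCOC)c(OCOC)c(CC=C(C)C)c2)o1 | intermediate
10 | methyl (E)-9-[3,4-bis(methoxymethoxy)-5-(3-methylbut-2-enyl)phenyl]-3,5,7-trioxonon-8-enoate | COC(=O)CC(=O)CC(=O)CC(=O)/C=C/c1cc(OCOC)c(OCOC)c(CC=C(C)C)c1 | intermediate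
11 | (E)-3-[3,4-bis(methoxymethoxy)-5-(3-methylbut-2-enyl)phenyl]-1-(2,4,6-trihydroxyphenyl)prop-2-en-1-one | O=C(/C=C/c1cc(OCOC)c(OCOC)c(CC=C(C)C)c1)c1c(O)cc(O)cc1O | intermediate
12 | 3-methylbut-2-en-1-ol | CC(C)=CCO | starting material
13 | (E)-3-[3,4-bis(methoxymethoxy)-5-(3-methylbut-2-enyl)phenyl]-1-[2,6-dihydroxy-4-(3-methylbut-2-enyloxy)phenyl]prop-2-en-1-one | O=C(/C=C/c1cc(OCOC)c(OCOC)c(CC=C(C)C)c1)c1c(O)cc(OCC=C(C)C)cc1O | intermediate
14 | (E)-3-[3,4-bis(methoxymethoxy)-5-(3-methylbut-2-enyl)phenyl]-1-[2-hydroxy-6-(methoxymethoxy)-4-(3-methylbut-2-enyloxy)phenyl]prop-2-en-1-one | O=C(/C=C/c1cc(OCOC)c(OCOC)c(CC=C(C)C)c1)c1c(O)cc(OCC=C(C)C)cc1OCOC | intermediate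
15 | trans-2-[3,4-bis(methoxymethoxy)-5-(3-methylbut-2-enyl)phenyl]-3-hydroxy-5-(methoxymethoxy)-7-(3-methylbut-2-enyloxy)-2,3-dihydrochromen-4-one (racemic, one enantiomer drawn) | CC(C)=CCc1cc(cc(OCOC)c1OCOC)[C@@H]2[C@H](C(=O)c3c(OCOC)cc(OCC=C(C)C)cc3O2)O | intermediate
16 | 2-[3,4-bis(methoxymethoxy)-5-(3-methylbut-2-enyl)phenyl]-3-hydroxy-5-(methoxymethoxy)-7-(3-methylbut-2-enyloxy)chromen-4-one | O=c1c(O)c(-c2cc(OCOC)c(OCOC)c(CC=C(C)C)c2)oc2cc(OCC=C(C)C)cc(OCOC)c12 | intermediate
17 | 2-[3,4-bis(methoxymethoxy)-5-(3-methylbut-2-enyl)phenyl]-3,7-dihydroxy-5-(methoxymethoxy)-8-(2-methylbut-3-en-2-yl)chromen-4-one | C=CC(C)(C)c1c(O)cc(OCOC)c2c(=O)c(O)c(-c3cc(OCOC)c(OCOC)c(CC=C(C)C)c3)oc12 | intermediate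
18 | 2-[3,4-dihydroxy-5-(3-methylbut-2-enyl)phenyl]-3,5,7-trihydroxy-8-(2-methylbut-3-en-2-yl)chromen-4-one | C=CC(C)(C)c1c(O)cc(O)c2c(=O)c(O)c(-c3cc(O)c(O)c(CC=C(C)C)c3)oc12 | target

Total step count: 10. Longest linear sequence: 10 steps (1 → 18); compounds 3, 5, 7 and 12 enter without prior steps.

**Steps most likely to fail**

Step 5. The opened chain may fold the other way (aldol attack of C2 on the C7 carbonyl). It may also fall back to a lactone or a 4-pyranone by O-cyclisation, or the chalcone may close on by oxa-Michael addition during the long heating. The fallback gives up the refolding and assembles the chalcone by Claisen–Schmidt condensation. It sets out from aldehyde 4 and rejoins the route at 14. Purchased 2,4,6-trihydroxyacetophenone is etherified at O4 with 12 (PPh3, DIAD, THF, 0 °C) to give 1-[2,6-dihydroxy-4-(3-methylbut-2-enyloxy)phenyl]ethanone F1. One ortho hydroxyl is capped (MOMCl, iPr2NEt, CH2Cl2) to give 1-[2-hydroxy-6-(methoxymethoxy)-4-(3-methylbut-2-enyloxy)phenyl]ethanone F2. F2 is then condensed with 4 (KOH, EtOH, rt) to give 14, and steps 8–10 follow unchanged.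

Step 4. The dianion may add in conjugate fashion to the β-carbon of the cinnamoyl unit, or the sparingly soluble dilithio salt may react too slowly with the amide. The fallback replaces acylation by carbonyl addition and oxidation. It sets out from 6 and rejoins the route at 9. Reduction of 6 (iBu2AlH, THF, −78 °C) gives (E)-3-[3,4-bis(methoxymethoxy)-5-(3-methylbut-2-enyl)phenyl]prop-2-enal F3. This far more electrophilic carbonyl takes up the dianion 8 in kinetic 1,2 fashion at −78 °C, giving racemic 4-hydroxy-6-{(E)-4-[3,4-bis(methoxymethoxy)-5-(3-methylbut-2-enyl)phenyl]-2-hydroxybut-3-enyl}pyran-2-one F4. Oxidation of the allylic alcohol (Dess–Martin periodinane, NaHCO3, CH2Cl2) then gives 9.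

Step 9. The shift may show poor site selectivity between C8 and C6. The Lewis acid may ionise the O7–prenyl bond so that the group is lost or returned without inversion, or the 3-hydroxy-4-keto unit may tie up the catalyst. The fallback moves the rearrangement to the chalcone stage, where the carbonyl chelate of the 2'-OH fixes the double bond C3'=C4' and directs migration to C3', as in 4-allyloxy-2-hydroxyaryl ketones. It sets out from 14 and rejoins the route at 18. Heating 14 (Eu(fod)3, NaHCO3, PhCl, 80–90 °C) should give (E)-3-[3,4-bis(methoxymethoxy)-5-(3-methylbut-2-enyl)phenyl]-1-[2,4-dihydroxy-6-(methoxymethoxy)-3-(2-methylbut-3-en-2-yl)phenyl]prop-2-en-1-one F5. The unchelated 4'-OH is capped (MOMCl, iPr2NEt, CH2Cl2) to give (E)-3-[3,4-bis(methoxymethoxy)-5-(3-methylbut-2-enyl)phenyl]-1-[2-hydroxy-4,6-bis(methoxymethoxy)-3-(2-methylbut-3-en-2-yl)phenyl]prop-2-en-1-one F6. Algar–Flynn–Oyamada oxidation through the only free hydroxyl (H2O2, NaOH, MeOH) places the side chain at C8 in 2-[3,4-bis(methoxymethoxy)-5-(3-methylbut-2-enyl)phenyl]-3-hydroxy-5,7-bis(methoxymethoxy)-8-(2-methylbut-3-en-2-yl)chromen-4-one F7. The conditions of step 10 then convert F7 into 18.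

**Further compounds**
F1 | step 5 | 1-[2,6-dihydroxy-4-(3-methylbut-2-enyloxy)phenyl]ethanone | CC(=O)c1c(O)cc(OCC=C(C)C)cc1O
F2 | step 5 | 1-[2-hydroxy-6-(methoxymethoxy)-4-(3-methylbut-2-enyloxy)phenyl]ethanone | CC(=O)c1c(O)cc(OCC=C(C)C)cc1OCOC
F3 | step 4 | (E)-3-[3,4-bis(methoxymethoxy)-5-(3-methylbut-2-enyl)phenyl]prop-2-enal | O=C/C=C/c1cc(OCOC)c(OCOC)c(CC=C(C)C)c1
F4 | step 4 | 4-hydroxy-6-{(E)-4-[3,4-bis(methoxymethoxy)-5-(3-methylbut-2-enyl)phenyl]-2-hydroxybut-3-enyl}pyran-2-one (racemic) | O=c1cc(O)cc(CC(O)/C=C/c2cc(OCOC)c(OCOC)c(CC=C(C)C)c2)o1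
F5 | step 9 | (E)-3-[3,4-bis(methoxymethoxy)-5-(3-methylbut-2-enyl)phenyl]-1-[2,4-dihydroxy-6-(methoxymethoxy)-3-(2-methylbut-3-en-2-yl)phenyl]prop-2-en-1-one | O=C(/C=C/c1cc(OCOC)c(OCOC)c(CC=C(C)C)c1)c1c(O)c(C(C)(C)C=C)c(O)cc1OCOC
F6 | step 9 | (E)-3-[3,4-bis(methoxymethoxy)-5-(3-methylbut-2-enyl)phenyl]-1-[2-hydroxy-4,6-bis(methoxymethoxy)-3-(2-methylbut-3-en-2-yl)phenyl]prop-2-en-1-one | O=C(/C=C/c1cc(OCOC)c(OCOC)c(CC=C(C)C)c1)c1c(O)c(C(C)(C)C=C)c(OCOC)cc1OCOC
F7 | step 9 | 2-[3,4-bis(methoxymethoxy)-5-(3-methylbut-2-enyl)phenyl]-3-hydroxy-5,7-bis(methoxymethoxy)-8-(2-methylbut-3-en-2-yl)chromen-4-one | C=CC(C)(C)c1c(OCOC)cc(OCOC)c2c(=O)c(O)c(-c3cc(OCOC)c(OCOC)c(CC=C(C)C)c3)oc12
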